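Ring numbering used below: C1 carbinol carbon, C2 the C(CH3)2 carbon, C3–C5 the three ring CH2, C6 the CH(CH3) carbon. Retrosynthesis cuts, in order: the acetate; the C–C bond between the iodo-olefin carbon and the vinylbutenolide (Stille); the bond from the chain CH2CH2 to the olefin carbon that carries CH2O (carbomagnesiation); the trisubstituted olefin (carboalumination, epoxide opening); the C1–side-chain bond (acetylide addition); last, together, the ring bonds C2–C3 and C4–C5.
Forward: the cyclohexane ring is made first, in one step; the chain is then grown outward from C1 in a linear way, and the butenolide is joined in the last step but one.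
Enabling feature: C1 lies between C(CH3)2 and CH(CH3), so the ring is an isopropyl isopropenyl ketone (C1 carbonyl, C2 nucleophilic enolate carbon, C5 electrophilic enone β-carbon) closed by a two-carbon C3–C4 unit.
Stereochemistry: an enantiopure p-tolylsulfinyl group on C4, a C–S bond the target lacks, fixes C4 in the ring closure; the axial methyl on C2 forces the C4 and C6 substituents equatorial, which relays C4 to C6 and locks the chair; axial acetylide attack then sets C1, and Raney nickel removes sulfur.
Olefin geometry: syn-carboalumination (E), alkoxide-directed anti-carbomagnesiation with iodinolysis (Z), stereoretentive Stille couplings (E).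

Key step: step 3

Assumption: ring closure under the (R)-sulfinyl group is taken to favour the (4R) epimer; if the sense is the opposite, the (S)-sulfoxide from the equally available (1S,2R,5S)-menthyl (R)-p-toluenesulfinate is used in the same way.

Step 1
Reactants: 1 (1R,2S,5R)-menthyl (S)-4-methylbenzenesulfinate; 2 vinylmagnesium bromide
Product: 3 (R)-1-(ethenesulfinyl)-4-methylbenzene [(R)-p-tolyl vinyl sulfoxide]
Conditions: THF/toluene, −78 → 0 °C; aq NH4Cl
Reagents that add atoms: none
Why: Andersen sulfoxide synthesis, in which the Grignard reagent displaces mentholate at sulfur with inversion, so the (S)-sulfinate should give the (R)-sulfoxide.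

Step 2
Reactants: 4 2-methylpentan-3-one
Product: 5 2,4-dimethylpent-1-en-3-one
Conditions: (CH2O)n, N-methylanilinium trifluoroacetate, THF, reflux
Reagents that add atoms: formaldehyde (as paraformaldehyde), C=O
Why: Mannich-type α-methylenation (iminium formation, then β-elimination of the amine) should occur at the CH2 α-position, the only one whose Mannich base can eliminate to an enone.

Step 3
Reactants: 5 2,4-dimethylpent-1-en-3-one; 3 (R)-p-tolyl vinyl sulfoxide
Product: 9 (4R,6S)-2,2,6-trimethyl-4-[(R)-4-methylbenzenesulfinyl]cyclohexan-1-one, via lithium dienolate 6 (not isolated), via α-sulfinyl carbanion 7 (not isolated), via lithium enolate 8 (not isolated)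
Conditions: LDA, THF, −78 °C; add 3, −78 → −20 °C; aq NH4Cl; then NaOMe (cat.), MeOH, 0 °C; chromatography to remove the C4 epimer
Reagents that add atoms: none
Why: LDA removes the only acidic proton of 5 (the isopropyl methine) to give the cross-conjugated dienolate 6, whose fully substituted carbon adds to the β-carbon of 3 and forms the C2–C3 bond; the α-sulfinyl carbanion 7 then adds to the terminal CH2 of the isopropenyl ketone, forms C4–C5 and gives enolate 8. The closest known reaction type is the double Michael reaction (Michael–Michael ring closure) of kinetic dienolates with vinyl sulfoxides or sulfones, a stepwise Diels–Alder reaction of a 2-oxydiene with an ethylene equivalent that does not need the s-cis diene geometry which the gem-dimethyl terminus forbids. The six-membered ring closes in the 6-endo-trig mode through a chair with the sulfinyl group equatorial. C4 is controlled by the sulfur stereocentre on the carbanionic carbon (the C4 epimers are diastereomers, so the minor one can be removed), and C6 is set by protonation and methoxide equilibration under thermodynamic control, because an axial group at C4 or C6 would be syn-diaxial to the axial methyl on C2, so both should end up equatorial and cis. The step needs C- over O-attack of 6 and 1,4- over 1,2-attack of 7, which the soft carbanion and the strain of the alternative four-membered ring should secure, and enolisation of 5 without amide addition, which the hindered base at −78 °C should favour.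

Step 4
Reactants: 9 sulfinyl ketone; 10 3,3-diethoxyprop-1-yne
Product: 12 (1R,4R,6S)-1-(3,3-diethoxyprop-1-yn-1-yl)-2,2,6-trimethyl-4-[(R)-4-methylbenzenesulfinyl]cyclohexan-1-ol, via lithium acetylide 11 (not isolated)
Conditions: 10, n-BuLi, THF, −78 °C; then 9, −78 → −20 °C; aq NH4Cl
Reagents that add atoms: none
Why: Carbonyl alkynylation (1,2-addition of an alkynyllithium), in which the chair locked by the equatorial C4 and C6 groups should be attacked axially by the slim nucleophile, anti to the axial C2 methyl that blocks the equatorial path, so the new C–C bond is cis to the C6 methyl and the hydroxyl trans.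

Step 5
Reactants: 12 propargylic alcohol
Product: 13 (1R,6S)-1-(3,3-diethoxypropyl)-2,2,6-trimethylcyclohexan-1-ol
Conditions: Raney Ni (W-2, excess), H2 (1 atm), EtOH, rt
Reagents that add atoms: none
Why: Raney nickel desulfurisation should cleave both C–S bonds of the sulfoxide and, under hydrogen, saturate the alkyne in the same operation, without touching a stereocentre or the acetal.

Step 6
Reactants: 13 acetal alcohol
Product: 15 (5R,10S)-6,6,10-trimethyl-1-oxaspiro[4.5]decan-2-ol (lactol, anomer mixture), via hydroxy aldehyde 14 (not isolated)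
Conditions: AcOH/THF/H2O (3:1:1), 40 °C
Reagents that add atoms: water, O
Why: Acid-catalysed acetal hydrolysis, after which the γ-hydroxy aldehyde should close to the five-membered lactol.

Step 7
Reactants: 15 lactol
Product: 16 (1R,6S)-1-(but-3-yn-1-yl)-2,2,6-trimethylcyclohexan-1-ol
Conditions: dimethyl (1-diazo-2-oxopropyl)phosphonate, K2CO3, MeOH, 0 °C → rt
Reagents that add atoms: dimethyl (1-diazo-2-oxopropyl)phosphonate, COP(=O)(OC)C(=[N+]=[N-])C(C)=O
Why: Ohira–Bestmann (Seyferth–Gilbert) homologation, in which the lactol reacts through its open aldehyde form to give the terminal alkyne under mild base that leaves the tertiary alcohol alone.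

Step 8
Reactants: 16 alkynol
Product: 19 (E)-6-[(1R,6S)-1-hydroxy-2,2,6-trimethylcyclohexyl]-4-methylhex-3-en-1-ol, via alkenylalane 17 (not isolated), via lithium alkenylalanate 18 (not isolated)
Conditions: Me3Al (3.5 equiv), Cp2ZrCl2 (0.3 equiv), CH2Cl2, 0 °C → rt; evaporate; n-BuLi, hexane, −78 °C; ethylene oxide, THF, −78 → 0 °C; aq Rochelle salt
Reagents that add atoms: trimethylaluminium, C[Al](C)C; ethylene oxide, C1CO1
Why: Negishi carboalumination adds CH3 and Al syn with Al on the terminal carbon, which fixes the E trisubstituted olefin, and the derived alanate should open ethylene oxide with retention of geometry while the tertiary hydroxyl is carried as its aluminium alkoxide.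

Step 9
Reactants: 19 diol
Product: 20 (1R,6S)-1-[(E)-6-bromo-3-methylhex-3-en-1-yl]-2,2,6-trimethylcyclohexan-1-ol
Conditions: CBr4, PPh3, CH2Cl2, 0 °C
Reagents that add atoms: carbon tetrabromide, BrC(Br)(Br)Br
Why: Appel reaction, an SN2 displacement of the alkoxyphosphonium group that should occur only at the primary carbinol because the tertiary one is too hindered.

Step 10
Reactants: 20 bromide; 21 prop-2-yn-1-ol
Product: 25 (Z)-2-{(E)-6-[(1R,6S)-1-hydroxy-2,2,6-trimethylcyclohexyl]-4-methylhex-3-en-1-yl}-3-iodoprop-2-en-1-ol, via Grignard reagent 22 (not isolated), via chloromagnesium propargyl alkoxide 23 (not isolated), via cyclic alkenylmagnesium 24 (not isolated)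
Conditions: 20, i-PrMgCl (1.0 equiv), THF, −20 °C, then Mg, THF, 45 °C; add to 21/i-PrMgCl (1.0 equiv) and CuI (15 mol %), THF, −10 °C → rt; I2, −30 → 0 °C; aq Na2S2O3
Reagents that add atoms: iodine, II
Why: Copper-catalysed anti-carbomagnesiation of the propargylic magnesium alkoxide should put the alkyl group on the internal alkyne carbon and magnesium on the terminal carbon cis to CH2O (five-membered chelate 24), and iodinolysis with retention then gives the Z iodide, the tertiary alcohol being masked in the flask as its magnesium alkoxide.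

Step 11
Reactants: 26 4-bromofuran-2(5H)-one; 27 (E)-1,2-bis(tributylstannyl)ethene
Product: 28 (E)-4-[2-(tributylstannyl)ethenyl]furan-2(5H)-one
Conditions: PdCl2(PPh3)2 (3 mol %), 27 (2.5 equiv), THF, 60 °C
Reagents that add atoms: none
Why: Stille coupling of the activated vinyl bromide with one C–Sn bond of the distannane, where the excess of 27 and the slower transmetallation of the electron-poor product should favour mono-coupling with retention of the E geometry.

Step 12
Reactants: 25 vinyl iodide; 28 stannane
Product: 29 4-[(1E,3Z,7E)-4-(hydroxymethyl)-10-[(1R,6S)-1-hydroxy-2,2,6-trimethylcyclohexyl]-8-methyldeca-1,3,7-trien-1-yl]furan-2(5H)-one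
Conditions: Pd2(dba)3 (5 mol %), AsPh3 (20 mol %), CuI (10 mol %), NMP, rt, dark
Reagents that add atoms: none
Why: Stille coupling of a vinyl iodide with a vinyl stannane under neutral conditions should retain both olefin geometries and tolerate the free hydroxyl groups and the butenolide.

Step 13
Reactants: 29 triene diol
Product: 30 target acetate
Conditions: Ac2O, pyridine, DMAP (cat.), CH2Cl2, 0 °C
Reagents that add atoms: acetic anhydride, CC(=O)OC(C)=O
Why: Acylation under nucleophilic catalysis should be selective for the primary allylic hydroxyl, the tertiary hydroxyl between two substituted carbons being inert under these conditions.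

Compound list
1 | (1R,2S,5R)-menthyl (S)-4-methylbenzenesulfinate | C[C@@H]1CC[C@H]([C@@H](C1)O[S@](=O)c1ccc(C)cc1)C(C)C | starting material
2 | vinylmagnesium bromide | C=C[Mg]Br | starting material
3 | (R)-1-(ethenesulfinyl)-4-methylbenzene | C=C[S@@](=O)c1ccc(C)cc1 | intermediate
4 | 2-methylpentan-3-one | CCC(=O)C(C)C | starting material
5 | 2,4-dimethylpent-1-en-3-one | C=C(C)C(=O)C(C)C | intermediate
6 | lithium 2,4-dimethylpenta-1,3-dien-3-olate | [Li+].C=C(C)C([O-])=C(C)C | intermediate
7 | lithium carbanion of 2,4,4-trimethyl-6-[(R)-p-tolylsulfinyl]hex-1-en-3-one (anion at C6) | [Li+].C=C(C)C(=O)C(C)(C)C[CH-][S@@](=O)c1ccc(C)cc1 | intermediate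
8 | lithium (4R)-2,6,6-trimethyl-4-[(R)-p-tolylsulfinyl]cyclohex-1-en-1-olate | [Li+].[O-]C1=C(C)C[C@@H]([S@@](=O)c2ccc(C)cc2)CC1(C)C | intermediate
9 | (4R,6S)-2,2,6-trimethyl-4-[(R)-4-methylbenzenesulfinyl]cyclohexan-1-one | O=C1[C@@H](C)C[C@@H]([S@@](=O)c2ccc(C)cc2)CC1(C)C | intermediate
10 | 3,3-diethoxyprop-1-yne | C#CC(OCC)OCC | starting material
11 | (3,3-diethoxyprop-1-yn-1-yl)lithium | [Li]C#CC(OCC)OCC | intermediate
12 | (1R,4R,6S)-1-(3,3-diethoxyprop-1-yn-1-yl)-2,2,6-trimethyl-4-[(R)-4-methylbenzenesulfinyl]cyclohexan-1-ol | CCOC(OCC)C#C[C@@]1(O)[C@@H](C)C[C@@H]([S@@](=O)c2ccc(C)cc2)CC1(C)C | intermediate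
13 | (1R,6S)-1-(3,3-diethoxypropyl)-2,2,6-trimethylcyclohexan-1-ol | CCOC(OCC)CC[C@@]1(O)[C@@H](C)CCCC1(C)C | intermediate
14 | 3-[(1R,6S)-1-hydroxy-2,2,6-trimethylcyclohexyl]propanal | O=CCC[C@@]1(O)[C@@H](C)CCCC1(C)C | intermediate
15 | (5R,10S)-6,6,10-trimethyl-1-oxaspiro[4.5]decan-2-ol | OC1CC[C@@]2(O1)[C@@H](C)CCCC2(C)C | intermediate
16 | (1R,6S)-1-(but-3-yn-1-yl)-2,2,6-trimethylcyclohexan-1-ol | C#CCC[C@@]1(O)[C@@H](C)CCCC1(C)C | intermediate
17 | (E)-alkenyldimethylalane from methylalumination of 16, tertiary oxygen as dimethylaluminium alkoxide | C[Al](C)/C=C(\C)CC[C@@]1(O[Al](C)C)[C@@H](C)CCCC1(C)C | intermediate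
18 | lithium butyl(dimethyl)alkenylalanate derived from 17 | [Li+].CCCC[Al-](C)(C)/C=C(\C)CC[C@@]1(O[Al](C)C)[C@@H](C)CCCC1(C)C | intermediate
19 | (E)-6-[(1R,6S)-1-hydroxy-2,2,6-trimethylcyclohexyl]-4-methylhex-3-en-1-ol | OCC/C=C(\C)CC[C@@]1(O)[C@@H](C)CCCC1(C)C | intermediate
20 | (1R,6S)-1-[(E)-6-bromo-3-methylhex-3-en-1-yl]-2,2,6-trimethylcyclohexan-1-ol | BrCC/C=C(\C)CC[C@@]1(O)[C@@H](C)CCCC1(C)C | intermediate
21 | prop-2-yn-1-ol | C#CCO | starting material
22 | bromomagnesium Grignard reagent of 20, tertiary oxygen as chloromagnesium alkoxide | Br[Mg]CC/C=C(\C)CC[C@@]1(O[Mg]Cl)[C@@H](C)CCCC1(C)C | intermediate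
23 | chloromagnesium prop-2-yn-1-olate | C#CCO[Mg]Cl | intermediate
24 | cyclic (Z)-alkenylmagnesium alkoxide (2,5-dihydro-1,2-oxamagnesole) from anti-addition of 22 to 23 | [Mg]1OCC(=C1)CC/C=C(\C)CC[C@@]2(O[Mg]Cl)[C@@H](C)CCCC2(C)C | intermediate
25 | (Z)-2-{(E)-6-[(1R,6S)-1-hydroxy-2,2,6-trimethylcyclohexyl]-4-methylhex-3-en-1-yl}-3-iodoprop-2-en-1-ol | OC/C(=C\I)CC/C=C(\C)CC[C@@]1(O)[C@@H](C)CCCC1(C)C | intermediate
26 | 4-bromofuran-2(5H)-one | O=C1C=C(Br)CO1 | starting material
27 | (E)-1,2-bis(tributylstannyl)ethene | CCCC[Sn](CCCC)(CCCC)/C=C/[Sn](CCCC)(CCCC)CCCC | starting material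
28 | (E)-4-[2-(tributylstannyl)ethenyl]furan-2(5H)-one | CCCC[Sn](CCCC)(CCCC)/C=C/C1=CC(=O)OC1 | intermediate
29 | 4-[(1E,3Z,7E)-4-(hydroxymethyl)-10-[(1R,6S)-1-hydroxy-2,2,6-trimethylcyclohexyl]-8-methyldeca-1,3,7-trien-1-yl]furan-2(5H)-one | OC/C(=C\C=C\C1=CC(=O)OC1)CC/C=C(\C)CC[C@@]1(O)[C@@H](C)CCCC1(C)C | intermediate
30 | acetate of the primary alcohol of 29 (CNP0366059.1) | CC(=O)OC/C(=C\C=C\C1=CC(=O)OC1)CC/C=C(\C)CC[C@@]1(O)[C@@H](C)CCCC1(C)C | target

Total step count: 13. Longest linear sequence: 11 steps (steps 2–10, 12, 13 from 4; the branch from 1 is equally long).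

Steps most likely to fail

1. Step 3. The hindered, fully substituted enolate carbon may add only slowly to the weakly electrophilic vinyl sulfoxide, the amide base may add to the enone instead of deprotonating it, or facial control at C4 may be low, so that much material is lost as the C4 epimer. The fallback keeps the annulation but moves enantiocontrol to a reagent-controlled protonation. It sets out from 5: dienolate 6 is combined with phenyl vinyl sulfone, a stronger acceptor, to give racemic cis-2,2,6-trimethyl-4-(phenylsulfonyl)cyclohexan-1-one F1. Buffered sodium amalgam (Na2HPO4, MeOH, −20 °C) removes the sulfonyl group and gives racemic 2,2,6-trimethylcyclohexan-1-one F2. LDA and TMSCl give the trimethylsilyl enol ether F3. Enantioselective protonation with a BINOL monomethyl ether·SnCl4 complex (a Lewis-acid-assisted chiral Brønsted acid, the BINOL enantiomer chosen to deliver S) gives (S)-2,2,6-trimethylcyclohexan-1-one F4. Addition of acetylide 11 gives the sulfur-free propargylic alcohol F5, and hydrogenation over Pd/C comes back to the route at 13.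

2. Step 4. Equatorial attack or enolisation may compete with axial attack, which would give poor facial selectivity at C1 or low conversion. The fallback delivers the first side-chain carbon by ylide instead of acetylide and sets out from 9. Dimethylsulfonium methylide (Me3S+ I−, n-BuLi, THF, −10 °C; Corey–Chaykovsky reaction, kinetic axial methylene transfer, the sulfoxonium ylide giving access to the other face) gives the spiro-epoxide F6. Opening at the epoxide CH2 with dilithioacetate (AcOH, 2 LDA, THF, 45 °C) and acidification gives the sulfinyl spiro-γ-lactone F7. Raney nickel removes the sulfinyl group to give the lactone F8, and DIBAL-H (CH2Cl2, −78 °C) comes back to the route at lactol 15.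

3. Step 10. The alkoxide-bearing Grignard reagent may be consumed by the acetylenic C–H of the propargyl alkoxide faster than it adds, or the carbomagnesiation may stall, which would waste the advanced fragment. The fallback replaces the anti-carbomagnesiation by a syn-carbocupration of an ynoate that has no acidic hydrogen; it sets out from 20 through Grignard reagent 22. Transmetallation to the alkylcopper (CuBr·SMe2, THF, −78 °C) and syn-addition to ethyl 4-[(tert-butyldimethylsilyl)oxy]but-2-ynoate (TMSCl) should give the Z-enoate F9, with the silyloxymethyl group cis to the ester. DIBAL-H gives the allylic alcohol F10, MnO2 the enal F11, and Takai olefination (CrCl2, CHI3) the (1E,3Z)-iododiene F12. Stille coupling with 4-(tributylstannyl)furan-2(5H)-one gives the silyl ether F13, and HF·pyridine comes back to the route at 29.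

Further compounds
F1 | step 3 | rac-(4R*,6S*)-2,2,6-trimethyl-4-(phenylsulfonyl)cyclohexan-1-one (racemate, one enantiomer drawn) | O=C1[C@@H](C)C[C@@H](S(=O)(=O)c2ccccc2)CC1(C)C
F2 | step 3 | rac-2,2,6-trimethylcyclohexan-1-one | CC1CCCC(C)(C)C1=O
F3 | step 3 | trimethyl[(2,6,6-trimethylcyclohex-1-en-1-yl)oxy]silane | CC1=C(O[Si](C)(C)C)C(C)(C)CCC1
F4 | step 3 | (S)-2,2,6-trimethylcyclohexan-1-one | O=C1[C@@H](C)CCCC1(C)C
F5 | step 3 | (1R,6S)-1-(3,3-diethoxyprop-1-yn-1-yl)-2,2,6-trimethylcyclohexan-1-ol | CCOC(OCC)C#C[C@@]1(O)[C@@H](C)CCCC1(C)C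
F6 | step 4 | (3R,6R,8S)-4,4,8-trimethyl-6-[(R)-4-methylbenzenesulfinyl]-1-oxaspiro[2.5]octane | C1O[C@@]12[C@@H](C)C[C@@H]([S@@](=O)c3ccc(C)cc3)CC2(C)C
F7 | step 4 | (5R,8R,10S)-6,6,10-trimethyl-8-[(R)-4-methylbenzenesulfinyl]-1-oxaspiro[4.5]decan-2-one | O=C1CC[C@@]2(O1)[C@@H](C)C[C@@H]([S@@](=O)c3ccc(C)cc3)CC2(C)C
F8 | step 4 | (5R,10S)-6,6,10-trimethyl-1-oxaspiro[4.5]decan-2-one | O=C1CC[C@@]2(O1)[C@@H](C)CCCC2(C)C
F9 | step 10 | ethyl (2Z,6E)-3-{[(tert-butyldimethylsilyl)oxy]methyl}-9-[(1R,6S)-1-hydroxy-2,2,6-trimethylcyclohexyl]-7-methylnona-2,6-dienoate | CCOC(=O)/C=C(\CO[Si](C)(C)C(C)(C)C)CC/C=C(\C)CC[C@@]1(O)[C@@H](C)CCCC1(C)C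
F10 | step 10 | (2Z,6E)-3-{[(tert-butyldimethylsilyl)oxy]methyl}-9-[(1R,6S)-1-hydroxy-2,2,6-trimethylcyclohexyl]-7-methylnona-2,6-dien-1-ol | OC/C=C(\CO[Si](C)(C)C(C)(C)C)CC/C=C(\C)CC[C@@]1(O)[C@@H](C)CCCC1(C)C
F11 | step 10 | (2Z,6E)-3-{[(tert-butyldimethylsilyl)oxy]methyl}-9-[(1R,6S)-1-hydroxy-2,2,6-trimethylcyclohexyl]-7-methylnona-2,6-dienal | O=C/C=C(\CO[Si](C)(C)C(C)(C)C)CC/C=C(\C)CC[C@@]1(O)[C@@H](C)CCCC1(C)C
F12 | step 10 | (1R,6S)-1-[(3E,7Z,9E)-7-{[(tert-butyldimethylsilyl)oxy]methyl}-10-iodo-3-methyldeca-3,7,9-trien-1-yl]-2,2,6-trimethylcyclohexan-1-ol | I/C=C/C=C(\CO[Si](C)(C)C(C)(C)C)CC/C=C(\C)CC[C@@]1(O)[C@@H](C)CCCC1(C)C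
F13 | step 10 | tert-butyldimethylsilyl ether of the primary alcohol of 29 | CC(C)(C)[Si](C)(C)OC/C(=C\C=C\C1=CC(=O)OC1)CC/C=C(\C)CC[C@@]1(O)[C@@H](C)CCCC1(C)C
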